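(The runs stem from a simulated flask for substances that don't exist, and the scatter is random.)

Catalyst charged is conserved, free or lost, so I reckoned with the fraction still free and not with the fraction lost.

common to all: left-handed substrate 0.20 M; right-handed substrate 0.20 M; free catalyst 0.05 mol%
- Tuesday's: reagent 0.60 equiv; run made earlier
- Friday's: reagent 0.90 equiv; run made earlier
- flask: reagent 1.20 equiv

- Tuesday's (time / h: left-handed product / %): 1.33: 3.0; 2.50: 3.4; 5.00: 6.4; 8.00: 8.7; 15.0: 12.7
- Friday's (time / h: left-handed product / %): 1.33: 3.7; 4.00: 8.5; 8.00: 12.7; 12.0: 15.4; 15.0: 16.8

(each reading ± 0.5 percentage points)

- free catalyst is single-handed; left-handed substrate and right-handed substrate are mirror images of each other, charged as a racemate, each of them at the stated concentration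
- the earlier runs were read with a standard deviation of 0.5 percentage points
- no earlier run changes the charge of free catalyst; that part of a forecast is a guess

- apparent order in reagent when 10% of the left-handed substrate and right-handed substrate together are converted (percent change of the rate of making left-handed product for one percent more reagent charged)
- apparent order in free catalyst when 10% of the left-handed substrate and right-handed substrate together are converted (percent change of the rate of making left-handed product for one percent more free catalyst charged)

In both runs the left-handed product rate fell. Between early and late chords, Tuesday's run read a fade of 0.0580 /h and Friday's 0.124 /h, both rough readings. I booked the fade on the catalyst, as a pseudo-first-order loss scaling with reagent charged, which gave the flask 0.141 /h. The first readings, scaled the same way, gave the flask a starting rate of left-handed product of 0.0411 /h of the charged substrates.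

The left-handed product's share of the 10% is unseen, so I guessed 7.00% of the charge. My ladder for the flask then ran: the look at 1.70 h, the fade time at 7.09 h, and a reagent time, its charge over that starting rate at one per left-handed product, of 14.6 h. Since the look came sooner than that reagent time, I took [reagent] as roughly its charge up to the look.

Product made then goes as charge times (one minus f) over the fade, and the rate as charge times f. At fixed conversion, with [reagent], the substrates and the fade held, the order in catalyst is therefore the reciprocal of f, the fraction of charged catalyst still free at the look, 76.0%. I expected 1.32.

The forecast gave 1.2 in reagent and 1 in free catalyst: “No run varies the catalyst, so its order is a guess.”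

The flask gave 1.2 in reagent and 1.2 in free catalyst, and the 10% came at 2.03 h; at 2.00 h free catalyst stood at 81.1% of its charge, against my 76.0% at the look, and the reciprocal of that simulated fraction is 1.23, below my 1.32.

    reagent + free catalyst → spent catalyst (k = 0.480 /M/h)
    reagent + free catalyst + left-handed substrate → free catalyst + left-handed product (k = 3500 /M²/h)
    reagent + free catalyst + right-handed substrate → free catalyst + right-handed product (k = 1800 /M²/h)

In the flask both substrates turned while free catalyst lasted, the step of the left-handed substrate using reagent 1.9 times as fast as that of the right-handed at the start. By 200 h free catalyst stood at 0.0296% of its charge, with reagent at 30.8% of its own charge and left-handed product at 25.9% of the substrates charged.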